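## Analysis of the target

Numbering used throughout: ring C1 (bears the side chain), C2 (free OH), C3 (angelate), C4 (methyl and tertiary OH), C5 (ketone), C6 (angelate); chain C7 (carrying the exocyclic methylene C14), C8 (angelate), C9, C10 (OH), C11 (dimethyl carbinol); the ring face that carries the C1 side chain is called β, the opposite face α. The target is a monocyclic C15 (bisabolane-type) skeleton: one cyclohexanone in which every ring carbon is functionalised, joined at C1 to an oxygenated chain through the 1,1-disubstituted alkene C7=C14. It has seven stereocentres, five contiguous on the ring (C6, C1, C2, C3, C4; 1S,2S,3S,4R,6R) and two on the chain (8S,10S). On the ring the oxygens at C6, C2 and C3 are α (trans to the chain) and the C4 hydroxyl is β, so that in the chair with the C1, C2 and C6 substituents equatorial, O3 and O4 are trans-diaxial and O2/O3 are cis; on the chain O8 and O10 are 1,3-anti. Sensitive groups are the three angelates (Z to E isomerisation to tiglates), the C4/C5 α-ketol, the epimerisable α-acyloxy ketone carbon C6, and the diol monoesters O2/O3 and O8/O10, which can undergo acyl migration; ring dienes carrying an oxygen leaving group can aromatise. The difficulty is that seven oxygens must be told apart (three esters on chosen oxygens, four free hydroxyls) while the Z esters and the C7=C14 alkene survive every oxidation. The strategy rests on the C8–C10 unit next to C7=C14: a 1,3-anti diol in which only O8 is acylated is what an aldol followed by intramolecular hydride transfer from an aldehyde hemiacetal produces, and C1–C7/C14 plus the ring carbons and the C4 methyl map onto (S)-carvone.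

## Retrosynthetic reasoning

Target 25 is traced to its bis(triethylsilyl) ether 24 by cutting the two O–Si bonds at O10 and O11. These are the only hydroxyls that need masking during the ring oxidations, so the last step is a plain deprotection under mildly acidic fluoride.

In 24 the bond C3–O(ester) is cut and the acyl group is returned to O2, with C3 and C4 joined in a β-epoxide: epoxy ketone 22. The pattern in 24 (O3/O4 trans-diaxial, O2/O3 cis, ester on the axial O3, free equatorial O2) is what results when a trans-vicinal ester opens an epoxide through a fused dioxolan-2-ylium ion 23 that is then hydrolysed. This delivers O3 already acylated, so no hindered axial alcohol has to be esterified and O2 and O3 need no protecting-group differentiation. The forward reaction must open at C3 rather than C4 and collapse to the axial ester.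

The epoxide of 22 is removed to give enone 19, by way of epoxy alcohol 21 and allylic alcohol 20. The epoxide must sit on the β face, cis to the C1 chain. A direct conjugate epoxidation of 19 would be expected to attack axially in the locked half-chair, trans to the chain, giving the wrong face. The ketone is therefore reduced to the equatorial β-alcohol 20, which directs the epoxidation to its own face, and is then reoxidised; two redox steps buy a secure facial outcome.

Enone 19 is cut at the O6–acyl bond to give ketol 18 and one molecule of 6. The C6–O bond of 18 is then cut, through the cross-conjugated silyl dienol ether 17, back to the 2-angelate 16. The C6 oxygen enters anti to the C1 chain by Rubottom oxidation. Because C2 already carries its ester, the enolisation has no regiochemical choice: C6 is the only methylene next to the ketone.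

Ester 16 is cut at the O2–acyl bond to give alcohol 15 and a second molecule of 6, and the C2–O bond of 15 is cut, through the through-conjugated silyl dienol ether 14, back to 13. The C2 oxygen is put in first by vinylogous oxidation, again anti to the C1 chain. Each ring hydroxyl is esterified as soon as it is made, so every acylation meets a single free secondary hydroxyl and takes one equivalent of the acid. The O2 ester also protects the allylic alcohol during the second oxidation and later serves as the internal nucleophile for the epoxide.

Ether 13 is traced to alcohol 12 by cutting the O10–Si bond; the free hydroxyl is capped at once because it can take the neighbouring acyl group.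

Hydroxy ester 12 is cut at three bonds: C8–C9 (aldol), C10–H (hydride from the formyl group) and O8–C(acyl), leading to enal 3, ketone 5 and Z-enal 8. The cut is made here because it puts the first angelate on the one chain oxygen that needs it without any protecting group. It also joins a chiral-pool ring half to an achiral chain half and creates both chain stereocentres. The forward reaction must set C8 by reagent control, pass that information to C10 through a cyclic transition state, and keep the Z alkene of the donor.

Enal 3 comes from (S)-carvone 1 through allylic chloride 2 (C–Cl, then C=O at the isopropenyl methyl), ketone 5 from hydroxy ketone 4 by silylation, and enal 8 from angelic acid 6 through alcohol 7. All are short, standard operations, so the risk is concentrated in the three-component step.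

## Alternatives that were turned down

Alternative 1: The ring C2–O and C5–O bonds are cut together, the forward step being a [4+2] photooxygenation of a ring diene spanning C2 to C5 that closes the bridged endoperoxide A1. In its favour, two ring oxygens are set cis in one step from dioxygen, and base-induced opening of the peroxide would give the C2 hydroxyl and the C5 ketone directly. On that point it is stronger than the chosen route, which needs two separate enol ether oxidations. Against it: the substrate is a ring dienol of arene-hydrate type, prone to aromatise, and the C7=C14 alkene offers a competing ene pathway. O3 and O4 still have to be added trans across the remaining alkene of a bicyclic peroxide. The step forms no C–C bond and sets no chain stereocentre, so the chain with its 1,3-anti pattern must be built elsewhere. A1 carries free O6 and O8, so three angelates must later be placed selectively on a polyol. The chosen strategy offers in its place a convergent C–C bond formation that creates C8 and C10 with the ester already on O8.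

Alternative 2: The bonds C7–C8 and C14–C8 are cut, the forward step being a Kulinkovich coupling (ClTi(OiPr)3, cyclopentylmagnesium chloride) of a C1 vinyl group on a fully oxygenated ring with the methyl ester of the chain, closing cyclopropanol A2, which would later be opened to the methylene ketone. It is the most convergent of the plans, and it is stronger than the chosen route in that all ring oxygens are in place before the chain and its ester exist, so no late oxidation has to spare an angelate or the exocyclic alkene. Against it: the ring partner needs a long synthesis with three kinds of protecting group and the C5 ketone masked as an ether. The intermolecular ligand-exchange variant is demanding for a hindered vinyl group flanked by two oxygenated carbons and two free hydroxyls. After ring opening, C8 must still be reduced with 1,3-control from an acetonide oxygen that chelates poorly, and all three angelates must be installed at the end. The chosen strategy needs fewer protecting groups and obtains C7=C14 directly from carvone.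

Alternative 3: The C4–C5 bond is cut, the forward step being an intramolecular crossed benzoin reaction of an acyclic keto aldehyde under triazolylidene carbene catalysis, closing the cyclohexanone as ketol A3. It is stronger than the chosen route on one point: the tertiary carbinol C4 and the ketol are made in a single C–C bond-forming ring closure, whereas the chosen route needs a three-step directed epoxidation and an opening. Against it: the substrate must already carry four contiguous stereocentres and the whole chain, which means a long linear sequence. The aldehyde has an α-alkoxy stereocentre that can epimerise or be expelled from the acyl anion equivalent. Control at C4 rests on a flexible chain. A3 carries three benzyl-type ethers, a silyl ether and an acetonide, so many deprotections and a triple selective esterification follow. The chosen strategy takes the ring and C1 from the chiral pool and spends its one uncertain step on the chain, where the ester pattern falls out of the mechanism.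

Key step: step 6

Assumption: the facial selectivity of methyl ketone enolates bound to (C10H17)2BCl (the reagent made from α-pinene) is taken to hold for 5 and 3; the reagent enantiomer that gives 8S is chosen by trial.

## Route

Step 1
Reactants: 1 (S)-carvone
Product: 2 (5S)-5-(3-chloroprop-1-en-2-yl)-2-methylcyclohex-2-en-1-one
Conditions: Ca(OCl)2, CO2 (dry ice), CH2Cl2/H2O, 0 °C
Reagents that add atoms: calcium hypochlorite, [Ca+2].[O-]Cl.[O-]Cl
Why: Ene-type allylic chlorination by HOCl formed in the flask; only the electron-rich 1,1-disubstituted alkene reacts, the double bond shifts into the former methyl so the 2-propenyl pattern is regenerated, and the conjugated ring alkene and the C1 centre are untouched.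

Step 2
Reactants: 2 (5S)-5-(3-chloroprop-1-en-2-yl)-2-methylcyclohex-2-en-1-one
Product: 3 2-[(1S)-4-methyl-5-oxocyclohex-3-en-1-yl]prop-2-enal
Conditions: Me3NO (anhydrous), NaI (cat.), DMSO, rt
Reagents that add atoms: trimethylamine N-oxide, C[N+](C)(C)[O-]
Why: Kornblum-type N-oxide oxidation: iodide-assisted displacement of the allylic chloride by the N-oxide oxygen (SN2 and SN2′ give the same product here) and loss of trimethylamine give the aldehyde under non-acidic conditions that should not move the exocyclic alkene into conjugation with the ring.

Step 3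
Reactants: 4 3-hydroxy-3-methylbutan-2-one
Product: 5 3-methyl-3-(triethylsilyloxy)butan-2-one
Conditions: TESOTf, 2,6-lutidine, CH2Cl2, 0 °C
Reagents that add atoms: triethylsilyl trifluoromethanesulfonate, CC[Si](CC)(CC)OS(=O)(=O)C(F)(F)F
Why: Silyl triflate silylation of a tertiary alcohol; the ether keeps O11 out of boron and samarium chelates and out of hemiacetal formation in step 6.

Step 4
Reactants: 6 angelic acid
Product: 7 (Z)-2-methylbut-2-en-1-ol
Conditions: LiAlH4, Et2O, 0 °C
Reagents that add atoms: none
Why: Hydride reduction of the carboxylic acid; the trisubstituted alkene is not reduced and its Z geometry is not at risk in the absence of acid or a conjugated carbonyl in the product.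

Step 5
Reactants: 7 (Z)-2-methylbut-2-en-1-ol
Product: 8 (Z)-2-methylbut-2-enal
Conditions: MnO2, CH2Cl2, 0 °C; filtered solution used at once
Reagents that add atoms: none
Why: Neutral heterogeneous oxidation of an allylic alcohol; low temperature and immediate use limit isomerisation of the fragile Z-enal to the E isomer.

Step 6
Reactants: 5 3-methyl-3-(triethylsilyloxy)butan-2-one; 3 2-[(1S)-4-methyl-5-oxocyclohex-3-en-1-yl]prop-2-enal; 8 (Z)-2-methylbut-2-enal
Product: 12 (3S,5S)-5-hydroxy-6-methyl-2-[(1S)-4-methyl-5-oxocyclohex-3-en-1-yl]-6-(triethylsilyloxy)hept-1-en-3-yl (Z)-2-methylbut-2-enoate (O8 angelate, free O10, O11 silyl ether), via boron enolate 9 (not isolated), via boron aldolate 10 (not isolated), via free aldol 11 (not isolated)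
Conditions: (C10H17)2BCl (enantiomer chosen for the 8S aldol), Et3N, Et2O, 0 °C; 3, −78 → −20 °C; H2NCH2CH2OH, filtration, solvent change to THF; 8 (5 equiv), SmI2 (0.3 equiv), THF, −10 °C
Reagents that add atoms: none
Why: Proposed new method: ketone 5 can enolise only toward its methyl group, and the boron enolate 9 formed with (C10H17)2BCl and Et3N adds to the aldehyde of 3 (far more electrophilic than the ring enone) through a closed six-membered transition state, forming the C8–C9 bond. The isopinocampheyl ligands choose the Si face of the aldehyde (reagent control, C8 S), the C1 centre being three bonds away and of little influence. 2-Aminoethanol then takes over the boron as a chelated, precipitating borinate and releases aldol 11 without oxidant or aqueous work-up. Excess Z-enal 8 forms a hemiacetal on O8 (the only free hydroxyl, O11 being silylated), samarium (SmI2 is converted by the aldehyde into the active trivalent alkoxide) bridges the hemiacetal oxygen and the C10 ketone, and the hemiacetal hydrogen is passed to C10 through a chair in which the C8 substituent is equatorial, so that C10 follows from C8 as the 1,3-anti (10S) alcohol while the hemiacetal carbon becomes the ester carbonyl on O8. No ring is closed in this step. The closest known reaction types are the aldol–Tishchenko reaction of metal enolates with two equivalents of one aldehyde and the Evans–Tishchenko reduction of isolated β-hydroxy ketones; new are the one-flask use of a second, different aldehyde and an α,β-unsaturated Z-aldehyde as the hydride donor. The step needs aldehyde-over-enone chemoselectivity, retention of the Z geometry (the hydride shift does not touch the alkene, and amine and boron are filtered off before 8 is added) and 1,3-anti selectivity, which the bridged hemiacetal–ketone samarium chelate secures.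

Step 7
Reactants: 12 hydroxy ester from step 6
Product: 13 O10-triethylsilyl ether of 12 (O8 angelate; O10 and O11 as triethylsilyl ethers; ring unchanged)
Conditions: TESOTf, 2,6-lutidine, CH2Cl2, −78 °C
Reagents that add atoms: triethylsilyl trifluoromethanesulfonate, CC[Si](CC)(CC)OS(=O)(=O)C(F)(F)F
Why: Fast silylation with a silyl triflate and a hindered, non-nucleophilic base caps O10 before the O8 ester can migrate to it; no stereocentre is touched.

Step 8
Reactants: 13 bis(triethylsilyl) ether
Product: 15 2α-hydroxy enone (13 carrying a hydroxyl at C2, trans to the C1 chain), via linear TMS dienol ether 14 (not isolated)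
Conditions: TMSOTf, Et3N, CH2Cl2, 0 °C → rt (equilibration); DMDO, acetone/CH2Cl2, −78 °C; citric acid, MeOH, 0 °C
Reagents that add atoms: dimethyldioxirane, CC1(C)OO1
Why: Equilibrating silylation should give the through-conjugated dienol ether 14 (γ-deprotonation at C2), which is the thermodynamic isomer for cyclohexenones; in this vinylogous Rubottom oxidation the dioxirane attacks the terminal C2=C3 bond of the 1-silyloxy diene, the least hindered electron-rich alkene in the molecule, from the face anti to the adjacent C1 chain, and collapse returns the enone with the new hydroxyl α.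

Step 9
Reactants: 15 2α-hydroxy enone; 6 angelic acid
Product: 16 2α-angelate enone (15 with its C2 hydroxyl esterified; O8 and O2 angelates)
Conditions: 6 (1.2 equiv), 2,4,6-Cl3C6H2COCl, Et3N, toluene, rt; then 15, 70 °C (no DMAP)
Reagents that add atoms: none
Why: Yamaguchi-type esterification through the mixed 2,4,6-trichlorobenzoic anhydride without a nucleophilic catalyst, the conditions under which angelates are formed without Z to E isomerisation; 15 has a single free hydroxyl, so one equivalent of the acid is transferred, and the new ester masks the allylic alcohol during the next oxidation.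

Step 10
Reactants: 16 2α-angelate enone
Product: 18 6α-hydroxy 2α-angelate enone (16 carrying a hydroxyl at C6 trans to the C1 chain), via cross-conjugated TMS dienol ether 17 (not isolated)
Conditions: TMSOTf (1.3 equiv), Et3N, CH2Cl2, −78 °C; DMDO, acetone/CH2Cl2, −78 °C; citric acid, MeOH, 0 °C
Reagents that add atoms: dimethyldioxirane, CC1(C)OO1
Why: Kinetic soft enolisation removes a C6 methylene hydrogen (the γ position is now a tertiary, acyloxy-bearing C–H), giving 17; Rubottom oxidation of its C5=C6 enol ether bond should occur anti to the neighbouring C1 chain (6α), which is also the equatorial, thermodynamically preferred configuration of this epimerisable centre, and citric acid removes trimethylsilyl but not triethylsilyl groups.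

Step 11
Reactants: 18 6α-hydroxy 2α-angelate enone; 6 angelic acid
Product: 19 2α,6α,8-tris(angelate) enone
Conditions: 6 (1.5 equiv), 2,4,6-Cl3C6H2COCl, Et3N, toluene, rt; then 18, 70 °C (no DMAP)
Reagents that add atoms: none
Why: The same mixed-anhydride esterification, now of the only free hydroxyl, the C6 ketol; the 6α ester is the equatorial, thermodynamic epimer, and an O2 to O6 acyl shift in 18 would be without consequence because both oxygens end as angelates.

Step 12
Reactants: 19 tris(angelate) enone
Product: 20 5β-allylic alcohol (hydroxyl at C5 cis to the C1 chain, C3=C4 alkene retained)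
Conditions: NaBH4, CeCl3·7H2O, MeOH/THF, −78 °C
Reagents that add atoms: none
Why: Luche 1,2-reduction; with the C1, C2 and C6 substituents all equatorial the half-chair is locked and axial hydride delivery gives the equatorial β-alcohol, while esters and the other alkenes are not reduced.

Step 13
Reactants: 20 5β-allylic alcohol
Product: 21 3β,4β-epoxy-5β-alcohol
Conditions: VO(acac)2 (5 mol%), t-BuOOH, CH2Cl2, 0 °C → rt
Reagents that add atoms: tert-butyl hydroperoxide, CC(C)(C)OO
Why: Hydroxyl-directed epoxidation: the vanadium alkoxide of the C5 hydroxyl delivers oxygen to the face of C3=C4 that it occupies (β), and only the alkene of the allylic alcohol reacts, so C7=C14 and the angelates are spared.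

Step 14
Reactants: 21 epoxy alcohol
Product: 22 3β,4β-epoxy ketone
Conditions: Dess–Martin periodinane, NaHCO3, CH2Cl2, 0 °C → rt
Reagents that add atoms: none
Why: Buffered Dess–Martin oxidation of the only free hydroxyl returns the C5 ketone without opening the epoxide or moving an acyl group.

Step 15
Reactants: 22 3β,4β-epoxy ketone
Product: 24 O10,O11-bis(triethylsilyl) ether of the target (2α-OH, 3α-angelate, 4β-OH), via dioxolan-2-ylium ion 23 (not isolated)
Conditions: BF3·OEt2, CH2Cl2, −78 → −40 °C; then THF/H2O, NaHCO3, −40 → 0 °C
Reagents that add atoms: water, O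
Why: Neighbouring-group opening of an epoxide by a trans-vicinal ester: the carbonyl oxygen of the C2 angelate attacks C3 anti to the activated epoxide C–O bond (trans-diaxial Fürst–Plattner opening at the carbon remote from the ketone, cationic character at C4 being disfavoured), setting O3 α and O4 β in the fused ion 23; buffered hydrolysis goes through the orthoacid, which is known to open preferentially to the axial ester and equatorial alcohol, placing the angelate on O3 and freeing O2.

Step 16
Reactants: 24 bis(triethylsilyl) ether
Product: 25 target, (1S,2S,3S,4R,6R,8S,10S)-2,4,10,11-tetrahydroxy-5-oxo 3,6,8-tris(angelate) (CNP0215698.1)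
Conditions: HF·pyridine, pyridine, THF, 0 °C → rt
Reagents that add atoms: none
Why: Buffered acidic fluoride removes both triethylsilyl ethers; avoiding basic fluoride protects the α-ketol and the diol monoesters from rearrangement and acyl migration.

## Compound list

1 | (S)-carvone | CC1=CC[C@@H](CC1=O)C(C)=C | starting material
2 | (5S)-5-(3-chloroprop-1-en-2-yl)-2-methylcyclohex-2-en-1-one | C=C(CCl)[C@H]1CC=C(C)C(=O)C1 | intermediate
3 | 2-[(1S)-4-methyl-5-oxocyclohex-3-en-1-yl]prop-2-enal | C=C(C=O)[C@H]1CC=C(C)C(=O)C1 | intermediate
4 | 3-hydroxy-3-methylbutan-2-one | CC(=O)C(C)(C)O | starting material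
5 | 3-methyl-3-(triethylsilyloxy)butan-2-one | CC(=O)C(C)(C)O[Si](CC)(CC)CC | intermediate
6 | angelic acid, (Z)-2-methylbut-2-enoic acid | C/C=C(/C)C(=O)O | starting material
7 | (Z)-2-methylbut-2-en-1-ol | C/C=C(/C)CO | intermediate
8 | (Z)-2-methylbut-2-enal | C/C=C(/C)C=O | intermediate
9 | boron enolate, 3-methyl-3-(triethylsilyloxy)but-1-en-2-yl diisopinocampheylborinate (isopinocampheyl stereochemistry not shown here or in 10) | C=C(OB(C1CC2CC(C1C)C2(C)C)C1CC2CC(C1C)C2(C)C)C(C)(C)O[Si](CC)(CC)CC | intermediate
10 | boron aldolate, O8-diisopinocampheylborinate of aldol 11 (8S) | C=C([C@H]1CC=C(C)C(=O)C1)[C@H](CC(=O)C(C)(C)O[Si](CC)(CC)CC)OB(C1CC2CC(C1C)C2(C)C)C1CC2CC(C1C)C2(C)C | intermediate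
11 | aldol, (5S)-5-hydroxy-2-methyl-6-[(1S)-4-methyl-5-oxocyclohex-3-en-1-yl]-2-(triethylsilyloxy)hept-6-en-3-one | C=C([C@H]1CC=C(C)C(=O)C1)[C@@H](O)CC(=O)C(C)(C)O[Si](CC)(CC)CC | intermediate
12 | (3S,5S)-5-hydroxy-6-methyl-2-[(1S)-4-methyl-5-oxocyclohex-3-en-1-yl]-6-(triethylsilyloxy)hept-1-en-3-yl (Z)-2-methylbut-2-enoate | C=C([C@H]1CC=C(C)C(=O)C1)[C@H](C[C@H](O)C(C)(C)O[Si](CC)(CC)CC)OC(=O)/C(C)=C\C | intermediate
13 | O10-triethylsilyl ether of 12 | C=C([C@H]1CC=C(C)C(=O)C1)[C@H](C[C@H](O[Si](CC)(CC)CC)C(C)(C)O[Si](CC)(CC)CC)OC(=O)/C(C)=C\C | intermediate
14 | linear trimethylsilyl dienol ether of 13 (C2=C3, C4=C5, O5 silyl) | C=C([C@H]1C=CC(C)=C(O[Si](C)(C)C)C1)[C@H](C[C@H](O[Si](CC)(CC)CC)C(C)(C)O[Si](CC)(CC)CC)OC(=O)/C(C)=C\C | intermediate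
15 | 2α-hydroxy enone | C=C([C@H]1[C@H](O)C=C(C)C(=O)C1)[C@H](C[C@H](O[Si](CC)(CC)CC)C(C)(C)O[Si](CC)(CC)CC)OC(=O)/C(C)=C\C | intermediate
16 | 2α-angelate enone (O2 and O8 angelates) | C=C([C@H]1[C@H](OC(=O)/C(C)=C\C)C=C(C)C(=O)C1)[C@H](C[C@H](O[Si](CC)(CC)CC)C(C)(C)O[Si](CC)(CC)CC)OC(=O)/C(C)=C\C | intermediate
17 | cross-conjugated trimethylsilyl dienol ether of 16 (C3=C4, C5=C6; O5 trimethylsilyl) | C=C([C@H]1[C@H](OC(=O)/C(C)=C\C)C=C(C)C(O[Si](C)(C)C)=C1)[C@H](C[C@H](O[Si](CC)(CC)CC)C(C)(C)O[Si](CC)(CC)CC)OC(=O)/C(C)=C\C | intermediate
18 | 6α-hydroxy 2α-angelate enone | C=C([C@H]1[C@H](OC(=O)/C(C)=C\C)C=C(C)C(=O)[C@@H]1O)[C@H](C[C@H](O[Si](CC)(CC)CC)C(C)(C)O[Si](CC)(CC)CC)OC(=O)/C(C)=C\C | intermediate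
19 | 2α,6α,8-tris(angelate) enone | C=C([C@H]1[C@H](OC(=O)/C(C)=C\C)C=C(C)C(=O)[C@@H]1OC(=O)/C(C)=C\C)[C@H](C[C@H](O[Si](CC)(CC)CC)C(C)(C)O[Si](CC)(CC)CC)OC(=O)/C(C)=C\C | intermediate
20 | 5β-allylic alcohol of 19 | C=C([C@H]1[C@H](OC(=O)/C(C)=C\C)C=C(C)[C@@H](O)[C@@H]1OC(=O)/C(C)=C\C)[C@H](C[C@H](O[Si](CC)(CC)CC)C(C)(C)O[Si](CC)(CC)CC)OC(=O)/C(C)=C\C | intermediate
21 | 3β,4β-epoxy-5β-alcohol | C=C([C@H]1[C@H](OC(=O)/C(C)=C\C)[C@H]2O[C@@]2(C)[C@@H](O)[C@@H]1OC(=O)/C(C)=C\C)[C@H](C[C@H](O[Si](CC)(CC)CC)C(C)(C)O[Si](CC)(CC)CC)OC(=O)/C(C)=C\C | intermediate
22 | 3β,4β-epoxy ketone | C=C([C@H]1[C@H](OC(=O)/C(C)=C\C)[C@H]2O[C@@]2(C)C(=O)[C@@H]1OC(=O)/C(C)=C\C)[C@H](C[C@H](O[Si](CC)(CC)CC)C(C)(C)O[Si](CC)(CC)CC)OC(=O)/C(C)=C\C | intermediate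
23 | 2α,3α-fused 2-[(Z)-but-2-en-2-yl]-1,3-dioxolan-2-ylium ion, O4 as trifluoroborate | C=C([C@H]1[C@@H]2OC(/C(C)=C\C)=[O+][C@@H]2[C@@](C)(O[B-](F)(F)F)C(=O)[C@@H]1OC(=O)/C(C)=C\C)[C@H](C[C@H](O[Si](CC)(CC)CC)C(C)(C)O[Si](CC)(CC)CC)OC(=O)/C(C)=C\C | intermediate
24 | O10,O11-bis(triethylsilyl) ether of the target | C=C([C@H]1[C@H](O)[C@H](OC(=O)/C(C)=C\C)[C@@](C)(O)C(=O)[C@@H]1OC(=O)/C(C)=C\C)[C@H](C[C@H](O[Si](CC)(CC)CC)C(C)(C)O[Si](CC)(CC)CC)OC(=O)/C(C)=C\C | intermediate
25 | CNP0215698.1 | C=C([C@H]1[C@H](O)[C@H](OC(=O)/C(C)=C\C)[C@@](C)(O)C(=O)[C@@H]1OC(=O)/C(C)=C\C)[C@H](C[C@H](O)C(C)(C)O)OC(=O)/C(C)=C\C | target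

## Step count and least certain steps

Total: 16 steps. Longest linear sequence: 13 steps (steps 1, 2 and 6–16, from (S)-carvone).

Step 6 (key step, proposed new method). The most likely failures are loss of the Z geometry of 8 or of the newly formed ester by reversible conjugate addition of residual amine or alkoxide, and slow hydride transfer to the hindered α-silyloxy ketone. Slow transfer would leave time for retro-aldol cleavage, self-Tishchenko reaction of the aldehyde or migration of the acyl group from O8 to O10. The fallback uses known chemistry. It sets out from 3 and 5, whose boron aldol is stopped after the aminoethanol work-up and chromatographed to give aldol 11. Hydroxyl-directed reduction with Me4NBH(OAc)3 (MeCN/AcOH, −30 °C; Saksena–Evans reduction) should give the anti-1,3-diol F1. The allylic C8 hydroxyl, less hindered than the C10 hydroxyl next to the fully substituted silyloxy carbon, is then esterified with one equivalent of the mixed 2,4,6-trichlorobenzoic anhydride of 6. The fallback comes back to the route at 12.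

Step 8. The enolisation may stay under kinetic control, with deprotonation at C6 and oxidation there instead of at C2, or the dioxirane may attack the enol ether bond (C4) of 14 rather than its terminal alkene. The fallback inverts the order of the two ring oxidations and replaces steps 8 to 11. It sets out from 13, which under kinetic soft enolisation (TMSOTf, Et3N, −78 °C) gives the cross-conjugated dienol ether F2; Rubottom oxidation with DMDO and citric acid work-up gives the 6α-hydroxy enone F3. Two equivalents of lithium diisopropylamide (THF, −78 °C) then form the alkoxide, which blocks enolisation toward C6, and the extended dienolate; trapping with TMSCl gives the bis-silylated linear dienol ether F4. DMDO and citric acid work-up lead to the 2α,6α-dihydroxy enone F5, whose two hydroxyls are esterified together with two equivalents of 6 under the conditions of step 9. The fallback comes back to the route at 19.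

Step 15. The acyl group may isomerise to the tiglate while it is part of the alkenyl-substituted cation, the orthoacid may collapse toward the equatorial O2 ester, or the Lewis acid may induce acyl migration of the epoxy ketone with ring contraction. The fallback avoids the cation and makes the C3–O bond intermolecularly at the alcohol oxidation level. It sets out from 15, whose only free hydroxyl is silylated with TESCl and imidazole (DMF, 0 °C) to give the 2α-triethylsilyloxy enone F6. Kinetic enolisation (TMSOTf, Et3N, −78 °C) gives the cross-conjugated trimethylsilyl dienol ether F7, and DMDO followed by citric acid in MeOH gives the 2α-triethylsilyloxy 6α-hydroxy enone F8. Esterification of O6 with 6 as in step 11 gives the 6α-angelate F9, NaBH4/CeCl3·7H2O gives the 5β-allylic alcohol F10, and VO(acac)2/t-BuOOH gives the β-epoxy alcohol F11. Ti(OiPr)4 and 6 (CH2Cl2, rt) then open the chelated epoxy alcohol at C3, the carbon remote from the carbinol, with inversion, to give the 3α-angelate 4β,5β-diol F12. Dess–Martin oxidation of the only secondary hydroxyl gives the ketone F13, and HF·pyridine removes all three silyl groups. The fallback comes back at 25.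

Step 11. The activated acyl donor may isomerise from Z to E at 70 °C in the presence of amine, the ketol carbon C6 may epimerise, and the γ-acyloxy enone may begin to eliminate toward an aromatic ring under the same conditions; the same concerns apply in milder form to step 9. The fallback changes the mode of acyl transfer from a thermal reaction of the neutral alcohol to acylation of the alkoxide at low temperature. It sets out from 18 and 6: two equivalents of 6 are dehydrated with dicyclohexylcarbodiimide to angelic anhydride F14, 18 is converted into its lithium alkoxide with LiN(SiMe3)2 (1 equiv, THF, −78 °C) and treated with F14. The fallback comes back at 19.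

Step 2. The 2-substituted acrolein 3 may be consumed by conjugate addition or oligomerisation under the nucleophilic conditions, or the displacement of chloride may stall. The fallback reaches the aldehyde through the alcohol. It sets out from 2: KOAc with catalytic 18-crown-6 (MeCN, 60 °C) gives the allylic acetate F15, K2CO3 in MeOH at 0 °C gives the allylic alcohol F16, and MnO2 in CH2Cl2 oxidises it. The fallback comes back at 3.

## Further compounds

F1 | step 6 | anti-1,3-diol, (3S,5S)-6-methyl-2-[(1S)-4-methyl-5-oxocyclohex-3-en-1-yl]-6-(triethylsilyloxy)hept-1-ene-3,5-diol | C=C([C@H]1CC=C(C)C(=O)C1)[C@@H](O)C[C@H](O)C(C)(C)O[Si](CC)(CC)CC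
F2 | step 8 | cross-conjugated trimethylsilyl dienol ether of 13 (C3=C4, C5=C6) | C=C([C@H]1CC=C(C)C(O[Si](C)(C)C)=C1)[C@H](C[C@H](O[Si](CC)(CC)CC)C(C)(C)O[Si](CC)(CC)CC)OC(=O)/C(C)=C\C
F3 | step 8 | 6α-hydroxy enone | C=C([C@H]1CC=C(C)C(=O)[C@@H]1O)[C@H](C[C@H](O[Si](CC)(CC)CC)C(C)(C)O[Si](CC)(CC)CC)OC(=O)/C(C)=C\C
F4 | step 8 | linear dienol ether of F3 (C2=C3, C4=C5; O5 and O6 trimethylsilyl) | C=C([C@H]1C=CC(C)=C(O[Si](C)(C)C)[C@@H]1O[Si](C)(C)C)[C@H](C[C@H](O[Si](CC)(CC)CC)C(C)(C)O[Si](CC)(CC)CC)OC(=O)/C(C)=C\C
F5 | step 8 | 2α,6α-dihydroxy enone | C=C([C@H]1[C@H](O)C=C(C)C(=O)[C@@H]1O)[C@H](C[C@H](O[Si](CC)(CC)CC)C(C)(C)O[Si](CC)(CC)CC)OC(=O)/C(C)=C\C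
F6 | step 15 | 2α-triethylsilyloxy enone | C=C([C@H]1[C@H](O[Si](CC)(CC)CC)C=C(C)C(=O)C1)[C@H](C[C@H](O[Si](CC)(CC)CC)C(C)(C)O[Si](CC)(CC)CC)OC(=O)/C(C)=C\C
F7 | step 15 | cross-conjugated trimethylsilyl dienol ether of F6 (C3=C4, C5=C6) | C=C([C@H]1[C@H](O[Si](CC)(CC)CC)C=C(C)C(O[Si](C)(C)C)=C1)[C@H](C[C@H](O[Si](CC)(CC)CC)C(C)(C)O[Si](CC)(CC)CC)OC(=O)/C(C)=C\C
F8 | step 15 | 2α-triethylsilyloxy 6α-hydroxy enone | C=C([C@H]1[C@H](O[Si](CC)(CC)CC)C=C(C)C(=O)[C@@H]1O)[C@H](C[C@H](O[Si](CC)(CC)CC)C(C)(C)O[Si](CC)(CC)CC)OC(=O)/C(C)=C\C
F9 | step 15 | 2α-triethylsilyloxy 6α-angelate enone | C=C([C@H]1[C@H](O[Si](CC)(CC)CC)C=C(C)C(=O)[C@@H]1OC(=O)/C(C)=C\C)[C@H](C[C@H](O[Si](CC)(CC)CC)C(C)(C)O[Si](CC)(CC)CC)OC(=O)/C(C)=C\C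
F10 | step 15 | 5β-allylic alcohol of F9 | C=C([C@H]1[C@H](O[Si](CC)(CC)CC)C=C(C)[C@@H](O)[C@@H]1OC(=O)/C(C)=C\C)[C@H](C[C@H](O[Si](CC)(CC)CC)C(C)(C)O[Si](CC)(CC)CC)OC(=O)/C(C)=C\C
F11 | step 15 | 3β,4β-epoxy-5β-alcohol with 2α-triethylsilyloxy group | C=C([C@H]1[C@H](O[Si](CC)(CC)CC)[C@H]2O[C@@]2(C)[C@@H](O)[C@@H]1OC(=O)/C(C)=C\C)[C@H](C[C@H](O[Si](CC)(CC)CC)C(C)(C)O[Si](CC)(CC)CC)OC(=O)/C(C)=C\C
F12 | step 15 | 3α-angelate 4β,5β-diol with 2α-triethylsilyloxy group | C=C([C@H]1[C@H](O[Si](CC)(CC)CC)[C@H](OC(=O)/C(C)=C\C)[C@@](C)(O)[C@@H](O)[C@@H]1OC(=O)/C(C)=C\C)[C@H](C[C@H](O[Si](CC)(CC)CC)C(C)(C)O[Si](CC)(CC)CC)OC(=O)/C(C)=C\C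
F13 | step 15 | O2,O10,O11-tris(triethylsilyl) ether of the target | C=C([C@H]1[C@H](O[Si](CC)(CC)CC)[C@H](OC(=O)/C(C)=C\C)[C@@](C)(O)C(=O)[C@@H]1OC(=O)/C(C)=C\C)[C@H](C[C@H](O[Si](CC)(CC)CC)C(C)(C)O[Si](CC)(CC)CC)OC(=O)/C(C)=C\C
F14 | step 11 | angelic anhydride, (Z)-2-methylbut-2-enoic anhydride | C/C=C(/C)C(=O)OC(=O)/C(C)=C\C
F15 | step 2 | 2-[(1S)-4-methyl-5-oxocyclohex-3-en-1-yl]prop-2-en-1-yl acetate | C=C(COC(C)=O)[C@H]1CC=C(C)C(=O)C1
F16 | step 2 | (5S)-5-(3-hydroxyprop-1-en-2-yl)-2-methylcyclohex-2-en-1-one | C=C(CO)[C@H]1CC=C(C)C(=O)C1
A1 | alternative 1 | C2/C5 endoperoxide of the ring dienol (free O6 and O8, C10/C11 acetonide) | C=C([C@H]1[C@H](OO2)C=C(C)[C@H]2[C@@H]1O)[C@H](C[C@H](OC(C)(C)O3)C3(C)C)O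
A2 | alternative 2 | 1,2-disubstituted cyclopropanol joining the protected ring and the acetonide chain | O[C@]3(C[C@H](OC(C)(C)O4)C4(C)C)C[C@H]3[C@H]1[C@H](O)[C@H](O[Si](CC)(CC)CC)[C@@](C)(O)[C@@H](OCc2ccc(OC)cc2)[C@@H]1O[Si](CC)(CC)CC
A3 | alternative 3 | protected cyclohexanone with free C4 hydroxyl and complete side chain | C=C([C@H]1[C@H](O[Si](C)(C)C(C)(C)C)[C@H](OCc2ccc(OC)cc2)[C@@](C)(O)C(=O)[C@@H]1OCc1ccc(OC)cc1)[C@H](C[C@H](OC(C)(C)O2)C2(C)C)OCc1ccc(OC)cc1
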